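The runs were computed for substances that don't exist; noise was put on by code.

In the elm run the complex with two exchanged stands at 13.4% after 10.0 min, although 0.60 M of incoming ligand on 1 M of starting complex has room for 30.0%, since each such complex takes two ligands. The complex with one exchanged reads 0% by 12.0 min, so these readings don't show where the rest of the ligand stands, or whether it is spent.

| flask | starting complex | incoming ligand | remark | time |
|---|---|---|---|---|
| elm | 1 M | 0.60 M | run made earlier |  |
| maple | 1 M | 1.5 M | run made earlier |  |
| south-east | 1.0 M | 0.800 M |  | 25 min |
| north | 1.0 M | 1.00 M |  | 25 min |
| north-west | 1.0 M | 2.00 M |  | 25 min |

- elm (time / min: complex with one exchanged / %, complex with two exchanged / %): 0.667: 6.1, 4.1; 2.00: 3.8, 7.6; 4.00: 2.7, 11.7; 5.00: 1.1, 10.1; 8.00: 1.7, 12.9; 10.0: 0.9, 13.4; 12.0: 0, 11.7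
- maple (time / min: complex with one exchanged / %, complex with two exchanged / %): 1.00: 7.1, 18.3; 1.50: 5.1, 26.0; 2.50: 3.6, 35.4; 4.00: 2.4, 38.4; 5.00: 1.5, 40.1; 8.00: 0.4, 41.9; 12.0: 2.2, 47.8

(readings scatter by 1 percentage point)

- which of these holds the largest part of the starting complex at the end of south-east (complex with one exchanged / starting complex / complex with two exchanged)
- which of these holds the largest part of the starting complex at the end of north (complex with one exchanged / starting complex / complex with two exchanged)
- which of these holds the largest part of the starting complex at the end of north-west (complex with one exchanged / starting complex / complex with two exchanged)
- complex with one exchanged at the end of north, in percent of the starting complex charged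



I suppose that a complex which takes one ligand and fails to take the second leaves unseen, carrying that one ligand. Then a count holds once the ligand is spent. The complex touched equals the ligand charged minus the complex with two exchanged, so the untouched complex, in whatever form, exceeds the complex with two exchanged by [starting complex] minus [incoming ligand] as charged. I call this, as a share of the complex charged, the charge gap; in south-east it is 20.0%, and how the branching falls does not enter it.

So south-east should keep starting complex in front. In north the gap is 0%, so I hold untouched complex and complex with two exchanged level and can't separate them. In maple, if the ligand were spent, the gap of −50.0% beside the reading of 47.8% would leave −2.20% untouched, and a share can't be negative. So, as far as a reading with a scatter of 1 percentage point can show, maple still holds ligand at 12.0 min. North-west, with a gap of −100%, lies further that way, so the complex with two exchanged should lead. The complex with one exchanged reads 0% and 2.2% at 12.0 min, and I expect it below one point at 25 min.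

The forecast names starting complex, starting complex and complex with two exchanged for south-east, north and north-west, with 1% (0% to 3%) of complex with one exchanged in north, on the judgement “Starting complex dominates at 0.8 and 1.0 M”, where I hold north level.

The flasks give starting complex in south-east, complex with two exchanged in north and complex with two exchanged in north-west, with 0.167% of complex with one exchanged in north.

    starting complex + incoming ligand → leaving ligand + complex with one exchanged (k = 0.00656 M⁻¹ s⁻¹)
    complex with one exchanged + incoming ligand → leaving ligand + complex with two exchanged (k = 0.0386 M⁻¹ s⁻¹)
    complex with two exchanged → over-reaction product (k = 2.99 × 10⁻⁵ s⁻¹)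
    starting complex ⇌ dormant form (K = 0.357, k = 0.00495 s⁻¹)
    complex with one exchanged → side product (k = 0.0207 s⁻¹)

In north the forward exchange uses starting complex at 1.3 times the rate of its passing into the dormant form at the start, but at 0.030 times at 25.0 min. The dormant form then holds 8.08% beside 22.4% of starting complex, together 30.5% against 27.1% of complex with two exchanged. Counted the same way, south-east shows 22 points against its gap of 20.0%, and the neighbour charged with 0.25 M shows 75 points against a gap of 75.0%.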